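**Plan** (chromene numbering: O1, C2, C3, C4, C4a, C5–C8, C8a)
- Retrosynthesis: first cut the prenyl–carbon bond at the quaternary carbon of the cyclohexadienone ring, then the CH2 bridge at its bond to the trihydroxytoluene ring, then the pyran ring at C3–C2 and O1–C8a, so that C2, its two methyl groups and O1 come from acetone.
- Enabling feature: C8a sits between C8 (isobutyryl) and C4a. With C4 as an acetyl carbonyl, a fluorine on C8a is ortho to two C=O groups, and the acetyl CH3 is the future C3.
- Forward, chromene half: 5-fluororesorcinol is acylated twice and protected; aldol addition to acetone followed by ipso-substitution closes the pyranone ring; the C4 carbonyl is then removed (reduction, dehydration) and the phenols are freed.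
- Union: the chromene phenol is joined through its Mannich base to isobutyryl-methylphloroglucinol. The bridge then occupies the only free CH of that ring.
- Stereochemistry: the last step, a Pd-catalysed asymmetric dearomative prenylation at the methyl-bearing carbon, forms the cyclohexadienone ring and the single stereocentre (S) under ligand control.

Key step: step 4

Assumption: the (R,R) antipode of the Trost ligand is taken to deliver the S centre; the sense of induction for this nucleophile has to be assigned on the first run, and the (S,S) antipode is used instead if it proves opposite.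

**Step 1**
Reactants: 1 5-fluororesorcinol (5-fluorobenzene-1,3-diol)
Product: 2 1-(2-fluoro-4,6-dihydroxyphenyl)-2-methylpropan-1-one
Conditions: isobutyryl chloride (1.1 equiv), AlCl3 (3 equiv), CH2Cl2–PhNO2, 0 °C to rt; aq. HCl work-up
Reagents that add atoms: isobutyryl chloride, CC(C)C(Cl)=O
Why: Friedel–Crafts acylation of a resorcinol should enter at the position ortho to one OH and para to the other (here also ortho to F), because the position between the two OH groups is the more hindered one.

**Step 2**
Reactants: 2 1-(2-fluoro-4,6-dihydroxyphenyl)-2-methylpropan-1-one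
Product: 3 1-(3-acetyl-2-fluoro-4,6-dihydroxyphenyl)-2-methylpropan-1-one
Conditions: AcCl (1.5 equiv), AlCl3 (4 equiv), PhNO2, 60 °C; aq. HCl work-up
Reagents that add atoms: acetyl chloride, CC(Cl)=O
Why: a second Friedel–Crafts acylation should follow the pattern of the 4,6-diacylresorcinols and take the remaining position ortho to the free OH and para to the chelated OH, which puts both acyl groups next to fluorine.

**Step 3**
Reactants: 3 1-(3-acetyl-2-fluoro-4,6-dihydroxyphenyl)-2-methylpropan-1-one
Product: 4 1-[3-acetyl-2-fluoro-4,6-bis(methoxymethoxy)phenyl]-2-methylpropan-1-one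
Conditions: MOMCl (3 equiv), iPr2NEt (4 equiv), CH2Cl2, 0 °C to rt
Reagents that add atoms: chloromethyl methyl ether, COCCl
Why: O-alkylation of both phenols as methoxymethyl ethers removes the phenoxide donation that would shut down ipso-substitution at the C–F carbon, and the acetals tolerate amide base, hydride and amine base.

**Step 4**
Reactants: 4 1-[3-acetyl-2-fluoro-4,6-bis(methoxymethoxy)phenyl]-2-methylpropan-1-one, 5 acetone
Product: 8 5,7-bis(methoxymethoxy)-2,2-dimethyl-8-(2-methylpropanoyl)-2,3-dihydro-4H-chromen-4-one, via lithium enolate 6 (not isolated), via lithium aldolate 7 (not isolated)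
Conditions: LiN(SiMe3)2 (1.1 equiv), THF, −78 °C; acetone (5 equiv), −78 °C; then DMPU, −78 °C to 25 °C
Reagents that add atoms: none
Why: LiN(SiMe3)2 removes a proton from the acetyl CH3 (the isobutyryl methine is tertiary and shielded), the enolate 6 adds to acetone to make the C3–C2 bond, and the tertiary alkoxide 7 then attacks the fluorine-bearing carbon C8a, from whose Meisenheimer adduct fluoride leaves to make the O1–C8a bond. The closest known reaction types are the lithium-enolate aldol addition to a ketone and the alkoxide SNAr ring closure of ortho-fluoroaryl ketones to chroman-4-ones, run here as a domino that inverts the Kabbe chromanone condensation in that the ring oxygen comes from the ketone partner. The pyranone ring closes by a 6-exo-trig addition–elimination at C8a, the charge being taken up by the C8a=C8 bond and the isobutyryl carbonyl outside the new ring as well as by the C4 carbonyl. No stereocentre is formed. The step needs attack at C8a–F and not at the C5–OMOM carbon (also ortho to the C4 carbonyl), and it needs ring closure to outrun loss of acetone by retro-aldol. The far better leaving group and the double ortho-activation at C8a should secure the first, and excess acetone should secure the second, since retro-aldol is reversible whereas loss of fluoride as LiF is not.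

**Step 5**
Reactants: 8 5,7-bis(methoxymethoxy)-2,2-dimethyl-8-(2-methylpropanoyl)-2,3-dihydro-4H-chromen-4-one
Product: 9 rac-1-[4-hydroxy-5,7-bis(methoxymethoxy)-2,2-dimethyl-3,4-dihydro-2H-chromen-8-yl]-2-methylpropan-1-one
Conditions: NaBH4 (1 equiv), MeOH–THF, −10 to 0 °C
Reagents that add atoms: none
Why: borohydride 1,2-reduction should pick the ring carbonyl C4, which is held in the arene plane and flanked by a CH2, over the isobutyryl carbonyl, which is twisted between two ortho oxygens and shielded by isopropyl; the new C4 centre forms as a racemate and is removed in step 6.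

**Step 6**
Reactants: 9 rac-1-[4-hydroxy-5,7-bis(methoxymethoxy)-2,2-dimethyl-3,4-dihydro-2H-chromen-8-yl]-2-methylpropan-1-one
Product: 11 1-[5,7-bis(methoxymethoxy)-2,2-dimethyl-2H-chromen-8-yl]-2-methylpropan-1-one, via benzylic mesylate 10 (not isolated)
Conditions: MsCl (1.5 equiv), Et3N (4 equiv), CH2Cl2, 0 °C to rt
Reagents that add atoms: none
Why: mesylation followed by elimination should give the conjugated C3=C4 bond, because the benzylic mesylate ortho and para to alkoxy groups ionises readily and the amine removes H-3, while the basic medium keeps the acetals intact.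

**Step 7**
Reactants: 11 1-[5,7-bis(methoxymethoxy)-2,2-dimethyl-2H-chromen-8-yl]-2-methylpropan-1-one
Product: 12 1-(5,7-dihydroxy-2,2-dimethyl-2H-chromen-8-yl)-2-methylpropan-1-one
Conditions: HCl (2 M aq.), MeOH, 40 °C
Reagents that add atoms: none
Why: acid-catalysed acetal exchange to methanol should free both phenols, and the 2,2-dimethylchromene and the aryl ketone tolerate dilute acid.

**Step 8**
Reactants: 12 1-(5,7-dihydroxy-2,2-dimethyl-2H-chromen-8-yl)-2-methylpropan-1-one
Product: 13 1-{6-[(dimethylamino)methyl]-5,7-dihydroxy-2,2-dimethyl-2H-chromen-8-yl}-2-methylpropan-1-one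
Conditions: CH2(NMe2)2 (1.2 equiv), EtOH, rt
Reagents that add atoms: bis(dimethylamino)methane, CN(C)CN(C)C
Why: a phenolic Mannich reaction should take place at C6, the only unsubstituted ring carbon, which lies between the two OH groups.

**Step 9**
Reactants: 14 2-methylbenzene-1,3,5-triol (methylphloroglucinol)
Product: 15 1-(2,4,6-trihydroxy-3-methylphenyl)-2-methylpropan-1-one
Conditions: isobutyryl chloride (1.1 equiv), AlCl3 (3 equiv), CH2Cl2–PhNO2, 0 °C to rt; aq. HCl work-up
Reagents that add atoms: isobutyryl chloride, CC(C)C(Cl)=O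
Why: Friedel–Crafts acylation of the phloroglucinol should stop after one acyl group, since the two free positions are equivalent and the first acyl group deactivates the ring.

**Step 10**
Reactants: 13 1-{6-[(dimethylamino)methyl]-5,7-dihydroxy-2,2-dimethyl-2H-chromen-8-yl}-2-methylpropan-1-one, 15 1-(2,4,6-trihydroxy-3-methylphenyl)-2-methylpropan-1-one
Product: 17 1-[3-{[5,7-dihydroxy-2,2-dimethyl-8-(2-methylpropanoyl)-2H-chromen-6-yl]methyl}-2,4,6-trihydroxy-5-methylphenyl]-2-methylpropan-1-one, via ortho-quinone methide 16 (not isolated)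
Conditions: 1,4-dioxane, 90 °C, N2
Reagents that add atoms: none
Why: thermal loss of dimethylamine from the Mannich base should give an ortho-quinone methide, which is trapped in a conjugate (Friedel–Crafts type) addition by phloroglucinol 15 through its only free ring carbon, and rearomatisation makes the step irreversible.

**Step 11**
Reactants: 17 1-[3-{[5,7-dihydroxy-2,2-dimethyl-8-(2-methylpropanoyl)-2H-chromen-6-yl]methyl}-2,4,6-trihydroxy-5-methylphenyl]-2-methylpropan-1-one
Product: 18 (4S)-2-{[5,7-dihydroxy-2,2-dimethyl-8-(2-methylpropanoyl)-2H-chromen-6-yl]methyl}-3,5-dihydroxy-4-methyl-4-(3-methylbut-2-en-1-yl)-6-(2-methylpropanoyl)cyclohexa-2,5-dien-1-one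
Conditions: Pd2(dba)3·CHCl3 (2.5 mol%), (R,R)-DACH-phenyl Trost ligand [N,N'-((1R,2R)-cyclohexane-1,2-diyl)bis(2-(diphenylphosphanyl)benzamide)] (7.5 mol%), prenyl acetate (1.05 equiv), Et3N (2 equiv), CH2Cl2, 0 °C; dilute acid work-up
Reagents that add atoms: prenyl acetate (3-methylbut-2-en-1-yl acetate), CC(=O)OCC=C(C)C
Why: in a Tsuji–Trost asymmetric allylic alkylation with dearomatisation, the prenyl-palladium cation made by zerovalent palladium should be attacked at its CH2 end by the methyl-bearing ring carbon, the least hindered carbon nucleophile now that the bridge fills the former free CH, and the chiral pocket of the ligand selects the face of the planar phloroglucinolate and so sets the S quaternary centre, while O-prenyl ethers re-ionise under the catalyst.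

**Compound list**
1 | 5-fluororesorcinol (5-fluorobenzene-1,3-diol) | Oc1cc(O)cc(F)c1 | starting material
2 | 1-(2-fluoro-4,6-dihydroxyphenyl)-2-methylpropan-1-one | CC(C)C(=O)c1c(O)cc(O)cc1F | intermediate
3 | 1-(3-acetyl-2-fluoro-4,6-dihydroxyphenyl)-2-methylpropan-1-one | CC(C)C(=O)c1c(O)cc(O)c(C(C)=O)c1F | intermediate
4 | 1-[3-acetyl-2-fluoro-4,6-bis(methoxymethoxy)phenyl]-2-methylpropan-1-one | CC(C)C(=O)c1c(OCOC)cc(OCOC)c(C(C)=O)c1F | intermediate
5 | acetone | CC(C)=O | starting material
6 | lithium enolate of 4 at the acetyl group (not isolated) | [Li+].C=C([O-])c1c(F)c(C(=O)C(C)C)c(OCOC)cc1OCOC | intermediate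
7 | lithium aldolate, lithium 4-[2-fluoro-4,6-bis(methoxymethoxy)-3-(2-methylpropanoyl)phenyl]-2-methyl-4-oxobutan-2-olate (not isolated) | [Li+].CC(C)([O-])CC(=O)c1c(F)c(C(=O)C(C)C)c(OCOC)cc1OCOC | intermediate
8 | 5,7-bis(methoxymethoxy)-2,2-dimethyl-8-(2-methylpropanoyl)-2,3-dihydro-4H-chromen-4-one | CC(C)C(=O)c1c(OCOC)cc(OCOC)c2c1OC(C)(C)CC2=O | intermediate
9 | rac-1-[4-hydroxy-5,7-bis(methoxymethoxy)-2,2-dimethyl-3,4-dihydro-2H-chromen-8-yl]-2-methylpropan-1-one (racemic at C4) | CC(C)C(=O)c1c(OCOC)cc(OCOC)c2c1OC(C)(C)CC2O | intermediate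
10 | 4-methanesulfonate of 9, racemic (not isolated) | CC(C)C(=O)c1c(OCOC)cc(OCOC)c2c1OC(C)(C)CC2OS(C)(=O)=O | intermediate
11 | 1-[5,7-bis(methoxymethoxy)-2,2-dimethyl-2H-chromen-8-yl]-2-methylpropan-1-one | CC(C)C(=O)c1c(OCOC)cc(OCOC)c2c1OC(C)(C)C=C2 | intermediate
12 | 1-(5,7-dihydroxy-2,2-dimethyl-2H-chromen-8-yl)-2-methylpropan-1-one | CC(C)C(=O)c1c(O)cc(O)c2c1OC(C)(C)C=C2 | intermediate
13 | 1-{6-[(dimethylamino)methyl]-5,7-dihydroxy-2,2-dimethyl-2H-chromen-8-yl}-2-methylpropan-1-one | CC(C)C(=O)c1c(O)c(CN(C)C)c(O)c2c1OC(C)(C)C=C2 | intermediate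
14 | 2-methylbenzene-1,3,5-triol (methylphloroglucinol) | Cc1c(O)cc(O)cc1O | starting material
15 | 1-(2,4,6-trihydroxy-3-methylphenyl)-2-methylpropan-1-one | CC(C)C(=O)c1c(O)cc(O)c(C)c1O | intermediate
16 | ortho-quinone methide, 5-hydroxy-2,2-dimethyl-6-methylidene-8-(2-methylpropanoyl)-2H-chromen-7(6H)-one (not isolated) | C=C1C(=O)C(C(=O)C(C)C)=C2OC(C)(C)C=CC2=C1O | intermediate
17 | 1-[3-{[5,7-dihydroxy-2,2-dimethyl-8-(2-methylpropanoyl)-2H-chromen-6-yl]methyl}-2,4,6-trihydroxy-5-methylphenyl]-2-methylpropan-1-one | CC(C)C(=O)c1c(O)c(C)c(O)c(Cc2c(O)c3C=CC(C)(C)Oc3c(C(=O)C(C)C)c2O)c1O | intermediate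
18 | (4S)-2-{[5,7-dihydroxy-2,2-dimethyl-8-(2-methylpropanoyl)-2H-chromen-6-yl]methyl}-3,5-dihydroxy-4-methyl-4-(3-methylbut-2-en-1-yl)-6-(2-methylpropanoyl)cyclohexa-2,5-dien-1-one (CNP0301804.1) | CC(C)=CC[C@@]1(C)C(O)=C(Cc2c(O)c3c(c(C(=O)C(C)C)c2O)OC(C)(C)C=C3)C(=O)C(C(=O)C(C)C)=C1O | target

**Step count and risks**
Total step count: 11. Longest linear sequence: 10 steps (steps 1–8, 10 and 11 from 5-fluororesorcinol); step 9 is a one-step side branch.

The three steps most likely to fail:

Step 11. The catalyst may discriminate the two faces of the planar phloroglucinolate poorly. Prenylation may also occur at the bridge-bearing ring carbons, or a second time on the product anion. Fallback: setting out from 17, the prenylation is run without chiral control (Pd(PPh3)4, prenyl acetate, Et3N, THF, rt) to give the racemic form of the target F1. The enantiomers are then separated by preparative HPLC on an amylose tris(3,5-dimethylphenylcarbamate) phase, and the S enantiomer, assigned by circular dichroism or X-ray analysis, is 18, where the route is rejoined.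

Step 4. Retro-aldol loss of acetone from the tertiary aldolate, or dehydration to the enone, may outrun ring closure, and the enolate may be consumed by intermolecular substitution at C–F. Fallback: setting out from 4, fluoride is displaced by hydroxide (KOH, DMSO–H2O, 60 °C) to give the phenol 1-[3-acetyl-2-hydroxy-4,6-bis(methoxymethoxy)phenyl]-2-methylpropan-1-one F2. This phenol carries its only free OH between the two acyl groups. A Kabbe condensation with acetone (pyrrolidine, toluene, reflux), in which the ring oxygen comes from the phenol, then closes the pyranone ring and comes back to the route at 8.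

Step 5. Hydride may fail to distinguish the two aryl ketones, so that the isobutyryl group is reduced as well. Fallback: setting out from 8, kinetic enolisation at the C3 methylene and O-triflation (KN(SiMe3)2, PhNTf2, THF, −78 °C) gives the enol triflate 5,7-bis(methoxymethoxy)-2,2-dimethyl-8-(2-methylpropanoyl)-2H-chromen-4-yl trifluoromethanesulfonate F3. Palladium-catalysed formate reduction (Pd(OAc)2, PPh3, HCO2H, Et3N, DMF, 60 °C) removes the triflate and comes back to the route at 11 without passing through 9 and 10.

**Further compounds**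
F1 | step 11 | racemic 2-{[5,7-dihydroxy-2,2-dimethyl-8-(2-methylpropanoyl)-2H-chromen-6-yl]methyl}-3,5-dihydroxy-4-methyl-4-(3-methylbut-2-en-1-yl)-6-(2-methylpropanoyl)cyclohexa-2,5-dien-1-one | CC(C)=CCC1(C)C(O)=C(Cc2c(O)c3c(c(C(=O)C(C)C)c2O)OC(C)(C)C=C3)C(=O)C(C(=O)C(C)C)=C1O
F2 | step 4 | 1-[3-acetyl-2-hydroxy-4,6-bis(methoxymethoxy)phenyl]-2-methylpropan-1-one | CC(C)C(=O)c1c(OCOC)cc(OCOC)c(C(C)=O)c1O
F3 | step 5 | 5,7-bis(methoxymethoxy)-2,2-dimethyl-8-(2-methylpropanoyl)-2H-chromen-4-yl trifluoromethanesulfonate | CC(C)C(=O)c1c(OCOC)cc(OCOC)c2c1OC(C)(C)C=C2OS(=O)(=O)C(F)(F)F
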